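**Retrosynthetic overview**
- Feature: C2 and C3 of the dihydrofuran ring are vicinal stereocentres, each bonded to one arene (C2 to C1' of the trimethoxyphenyl ring, C3 to C3a of ring A), and C2 also carries O1. Both aryl–carbon bonds can therefore be made in one operation across an (E)-propenyl–boron unit in which boron stands for O1.
- Late disconnections: C5–propenyl (Suzuki coupling) back to C5–B (sterically controlled C–H borylation); O1–C7a (alkoxide displacing an aryl fluoride); C2–O back to C2–B (retentive oxidation).
- Key disconnection: C3–C3a and C2–C1' together, by conjunctive coupling of a propenylboronate, (3,4,5-trimethoxyphenyl)lithium and 2-fluoro-3-methoxyphenyl triflate.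
- Ring order: both arenes are bought; the dihydrofuran ring is the only ring formed, by O1–C7a closure (step 6) after the key step.

Key step: step 4

Numbering: benzofuran locants (O1, C2, C3, C3a, C4–C7, C7a); ring A is the benzo ring; "mac" is the cis-1,2-dimethylacenaphthene-1,2-diol ester group on boron.

Assumption: the sense of induction of MandyPhos is taken by analogy with simpler aryl/alkyl cases; (Sp,Sp) is written as the antipode meant to give (1R,2S)-10, and the equally available (Rp,Rp) ligand is used if a pilot run shows the opposite sense.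

**Step 1**
Reactants: 1 acenaphthylene-1,2-dione
Product: 2 cis-1,2-dimethyl-1,2-dihydroacenaphthylene-1,2-diol (meso)
Conditions: MeMgBr (3 equiv), THF, 0 °C to rt; then H2O; crystallisation
Reagents that add atoms: methylmagnesium bromide, C[Mg]Br
Why: Double Grignard addition to the 1,2-diketone, in which the second methyl should add anti to the bulky magnesium alkoxide formed first, so the cis (meso) diol should predominate and is freed of any trans isomer by crystallisation.

**Step 2**
Reactants: 3 (E)-prop-1-enylboronic acid; 2 cis-1,2-dimethyl-1,2-dihydroacenaphthylene-1,2-diol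
Product: 4 (E)-prop-1-enylboronic acid mac ester
Conditions: 4 Å molecular sieves, toluene, rt to 50 °C
Reagents that add atoms: none
Why: Boronic ester formation by condensation of a boronic acid with a cis-1,2-diol, driven by removal of water; the (E)-alkene is not touched.

**Step 3**
Reactants: 5 2-fluoro-3-methoxyphenol
Product: 6 2-fluoro-3-methoxyphenyl trifluoromethanesulfonate
Conditions: Tf2O (1.2 equiv), pyridine (2 equiv), CH2Cl2, 0 °C
Reagents that add atoms: trifluoromethanesulfonic anhydride, O=S(=O)(OS(=O)(=O)C(F)(F)F)C(F)(F)F
Why: O-Sulfonylation of a phenol (triflation), the standard way to make the aryl C–O bond ready for oxidative addition.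

**Step 4**
Reactants: 7 5-bromo-1,2,3-trimethoxybenzene; 4 (E)-prop-1-enylboronic acid mac ester; 6 2-fluoro-3-methoxyphenyl trifluoromethanesulfonate
Product: 10 mac ester of (1R,2S)-2-(2-fluoro-3-methoxyphenyl)-1-(3,4,5-trimethoxyphenyl)propylboronic acid, via (3,4,5-trimethoxyphenyl)lithium 8 (not isolated), via lithium propenyl(aryl)borate ate complex 9 (not isolated)
Conditions: t-BuLi (2.0 equiv), THF, −78 °C; then 4, −78 °C to rt; then Pd(OAc)2 (2 mol %), (Sp,Sp)-MandyPhos (C52H50FeN2P2, 2.4 mol %), 6, KOTf (2 equiv), THF, 60 °C
Reagents that add atoms: none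
Why: Zerovalent palladium inserts into the C–OTf bond of 6 to give a cationic arylpalladium species (divalent palladium) that binds the alkene of ate complex 9; this triggers a 1,2-metallate shift in which the trimethoxyphenyl group moves from boron to the boron-bearing carbon (future C2) on the face anti to palladium while palladium bonds to the methyl-bearing carbon (future C3), and reductive elimination then joins that carbon to ring A. The closest known reaction is the palladium-catalysed enantioselective conjunctive cross-coupling of β-substituted alkenylboron ate complexes carrying the mac ligand with aryllithiums and aryl triflates. No ring is closed in this step. Of the two new stereocentres, the relative configuration follows from the stereospecific anti addition of the two aryl groups across the (E)-alkene, and the absolute configuration from the alkene face selected by the MandyPhos-bound palladium. The step needs the metallate shift to outrun direct Suzuki–Miyaura transfer of the propenyl or aryl group and β-hydride elimination: the hindered mac ligand slows transmetallation, the triflate together with KOTf keeps palladium cationic and free of bromide, and the wide-bite-angle diphosphine speeds reductive elimination. The ortho fluorine of 6 is small and should not hinder oxidative addition or alkene binding.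

**Step 5**
Reactants: 10 mac ester of (1R,2S)-2-(2-fluoro-3-methoxyphenyl)-1-(3,4,5-trimethoxyphenyl)propylboronic acid
Product: 11 (1R,2R)-2-(2-fluoro-3-methoxyphenyl)-1-(3,4,5-trimethoxyphenyl)propan-1-ol
Conditions: 30% H2O2, 3 M NaOH, THF, 0 °C to rt
Reagents that add atoms: hydrogen peroxide, OO
Why: Alkaline peroxide oxidation of the C–B bond, in which carbon shifts from boron to oxygen with retention, so C1 keeps its configuration and C2 is untouched; the descriptor changes from S to R at C2 only because of ligand priorities, and diol 2 is released for recovery.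

**Step 6**
Reactants: 11 (1R,2R)-2-(2-fluoro-3-methoxyphenyl)-1-(3,4,5-trimethoxyphenyl)propan-1-ol
Product: 12 (2R,3R)-7-methoxy-3-methyl-2-(3,4,5-trimethoxyphenyl)-2,3-dihydro-1-benzofuran
Conditions: KOtBu (1.5 equiv), DMSO, 70 °C
Reagents that add atoms: none
Why: Intramolecular nucleophilic aromatic substitution (5-exo closure of O1–C7a) of the potassium alkoxide on the aryl fluoride, as known for 2-(2-fluoroaryl)ethanols; both positions ortho to the C–F carbon are substituted so no aryne can form, and no bond at C2 or C3 is broken, so the trans (2R,3R) arrangement carries over.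

**Step 7**
Reactants: 12 (2R,3R)-7-methoxy-3-methyl-2-(3,4,5-trimethoxyphenyl)-2,3-dihydro-1-benzofuran
Product: 13 (2R,3R)-7-methoxy-3-methyl-5-(4,4,5,5-tetramethyl-1,3,2-dioxaborolan-2-yl)-2-(3,4,5-trimethoxyphenyl)-2,3-dihydro-1-benzofuran
Conditions: [Ir(OMe)(cod)]2 (1.5 mol %), dtbpy (3 mol %), B2pin2 (1.0 equiv), THF, 80 °C
Reagents that add atoms: bis(pinacolato)diboron, CC1(C)OB(OC1(C)C)B1OC(C)(C)C(C)(C)O1
Why: Iridium-catalysed aromatic C–H borylation under steric control: C5 is the only arene C–H with no ortho substituent (C4 and C6 have one each, the two C–H of the trimethoxyphenyl ring have two), so boron should go to C5.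

**Step 8**
Reactants: 13 the C5 pinacol boronate; 14 (E)-1-bromoprop-1-ene
Product: 15 (2R,3R)-7-methoxy-3-methyl-5-[(E)-prop-1-enyl]-2-(3,4,5-trimethoxyphenyl)-2,3-dihydro-1-benzofuran (target)
Conditions: Pd(PPh3)4 (5 mol %), K2CO3 (aq), 1,4-dioxane, 80 °C, sealed tube, 14 in excess
Reagents that add atoms: none
Why: Suzuki–Miyaura coupling of an aryl pinacol boronate with an alkenyl bromide, which proceeds with retention of alkene geometry and does not involve the stereocentres.

**Compound list**
1 | acenaphthylene-1,2-dione | O=C1C(=O)c2cccc3cccc1c23 | starting material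
2 | cis-1,2-dimethyl-1,2-dihydroacenaphthylene-1,2-diol (meso, 1R,2S) | O[C@]1(C)c2cccc3cccc(c23)[C@]1(C)O | intermediate
3 | (E)-prop-1-enylboronic acid | C/C=C/B(O)O | starting material
4 | (E)-prop-1-enylboronic acid mac ester (cis-fused dioxaborolane) | C/C=C/B1O[C@]2(C)c3cccc4cccc(c34)[C@]2(C)O1 | intermediate
5 | 2-fluoro-3-methoxyphenol | COc1cccc(O)c1F | starting material
6 | 2-fluoro-3-methoxyphenyl trifluoromethanesulfonate | COc1cccc(OS(=O)(=O)C(F)(F)F)c1F | intermediate
7 | 5-bromo-1,2,3-trimethoxybenzene | COc1cc(Br)cc(OC)c1OC | starting material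
8 | (3,4,5-trimethoxyphenyl)lithium (formed in the flask) | [Li]c1cc(OC)c(OC)c(OC)c1 | intermediate
9 | lithium [(E)-prop-1-enyl](3,4,5-trimethoxyphenyl)borate of diol 2 (ate complex, formed in the flask, configuration at boron not defined) | [Li+].C/C=C/[B-]1(c2cc(OC)c(OC)c(OC)c2)O[C@]2(C)c3cccc4cccc(c34)[C@]2(C)O1 | intermediate
10 | mac ester of (1R,2S)-2-(2-fluoro-3-methoxyphenyl)-1-(3,4,5-trimethoxyphenyl)propylboronic acid | COc1cccc([C@@H](C)[C@H](c2cc(OC)c(OC)c(OC)c2)B2O[C@]3(C)c4cccc5cccc(c45)[C@]3(C)O2)c1F | intermediate
11 | (1R,2R)-2-(2-fluoro-3-methoxyphenyl)-1-(3,4,5-trimethoxyphenyl)propan-1-ol | COc1cccc([C@@H](C)[C@H](c2cc(OC)c(OC)c(OC)c2)O)c1F | intermediate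
12 | (2R,3R)-7-methoxy-3-methyl-2-(3,4,5-trimethoxyphenyl)-2,3-dihydro-1-benzofuran | c1cc(OC)c2c(c1)[C@@H](C)[C@H](c1cc(OC)c(OC)c(OC)c1)O2 | intermediate
13 | (2R,3R)-7-methoxy-3-methyl-5-(4,4,5,5-tetramethyl-1,3,2-dioxaborolan-2-yl)-2-(3,4,5-trimethoxyphenyl)-2,3-dihydro-1-benzofuran | CC1(C)OB(OC1(C)C)c1cc(OC)c2c(c1)[C@@H](C)[C@H](c1cc(OC)c(OC)c(OC)c1)O2 | intermediate
14 | (E)-1-bromoprop-1-ene | C/C=C/Br | starting material
15 | (2R,3R)-7-methoxy-3-methyl-5-[(E)-prop-1-enyl]-2-(3,4,5-trimethoxyphenyl)-2,3-dihydro-1-benzofuran | C/C=C/c1cc(OC)c2c(c1)[C@@H](C)[C@H](c1cc(OC)c(OC)c(OC)c1)O2 | target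

**Step count**
Total: 8 steps. Longest linear sequence: 7 steps (1, 2, 4, 5, 6, 7, 8).

**Steps most likely to fail**

Step 4. Direct Suzuki–Miyaura transfer of the propenyl or aryl group from the ate complex may outrun the metallate shift, or the ortho-substituted electrophile may erode facial selectivity. The fallback sets out from triflate 6 and returns at alcohol 11. Palladium-catalysed ketone α-arylation of commercial 1-(3,4,5-trimethoxyphenyl)propan-1-one with 6 (Pd2(dba)3, Xantphos, K3PO4, toluene, 90 °C) should give racemic 2-(2-fluoro-3-methoxyphenyl)-1-(3,4,5-trimethoxyphenyl)propan-1-one F1. Its α-aryl stereocentre is configurationally labile under base, so Noyori hydrogenation with dynamic kinetic resolution (RuCl2[(S)-xylbinap][(S)-daipen] or its antipode, chosen for the (1R) carbinol, KOtBu, i-PrOH, H2) should reduce one equilibrating enantiomer. Hydride delivery anti to ring A in a Felkin-type arrangement corresponds to the (1R,2R) diastereomer, which is 11.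

Step 6. Displacement of fluoride on the electron-rich ring may be sluggish, and the alkoxide may degrade on prolonged heating. The fallback sets out from boronate 4 (with ate complex 9 formed from 7 as before) and returns at 12, replacing fluorine by chlorine so that the ring is closed by palladium catalysis. Commercial 2-chloro-3-methoxyphenol is triflated as in step 3 to 2-chloro-3-methoxyphenyl trifluoromethanesulfonate F2. Conjunctive coupling as in step 4, with the triflate reacting in preference to the aryl chloride, should give the mac ester of (1R,2S)-2-(2-chloro-3-methoxyphenyl)-1-(3,4,5-trimethoxyphenyl)propylboronic acid F3. Oxidation as in step 5 gives (1R,2R)-2-(2-chloro-3-methoxyphenyl)-1-(3,4,5-trimethoxyphenyl)propan-1-ol F4. Intramolecular Buchwald-type C–O coupling (Pd(OAc)2, 2-(di-tert-butylphosphino)-1,1'-binaphthyl, Cs2CO3, toluene, 80 °C) then closes O1–C7a without touching C2 or C3.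

Step 7. Borylation may stray to C4 or C6, or a second boryl group may be introduced. The fallback sets out from 12 and returns at target 15, using an electrophilic, para-selective C–H functionalisation instead. Thianthrenation (thianthrene S-oxide, trifluoroacetic anhydride, HBF4·OEt2, MeCN, 0 °C to rt) should attack C5, which is para to O1 and unhindered, whereas the free positions of the trimethoxyphenyl ring are flanked on both sides. This should give 5-[(2R,3R)-7-methoxy-3-methyl-2-(3,4,5-trimethoxyphenyl)-2,3-dihydro-1-benzofuran-5-yl]thianthren-5-ium tetrafluoroborate F5. Suzuki–Miyaura coupling of this salt with (E)-prop-1-enylboronic acid 3 (Pd(dppf)Cl2, K3PO4, 1,4-dioxane/H2O, 60 °C) then gives 15 directly.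

**Further compounds**
F1 | step 4 | racemic 2-(2-fluoro-3-methoxyphenyl)-1-(3,4,5-trimethoxyphenyl)propan-1-one | COc1cccc(C(C)C(=O)c2cc(OC)c(OC)c(OC)c2)c1F
F2 | step 6 | 2-chloro-3-methoxyphenyl trifluoromethanesulfonate | COc1cccc(OS(=O)(=O)C(F)(F)F)c1Cl
F3 | step 6 | mac ester of (1R,2S)-2-(2-chloro-3-methoxyphenyl)-1-(3,4,5-trimethoxyphenyl)propylboronic acid | COc1cccc([C@@H](C)[C@H](c2cc(OC)c(OC)c(OC)c2)B2O[C@]3(C)c4cccc5cccc(c45)[C@]3(C)O2)c1Cl
F4 | step 6 | (1R,2R)-2-(2-chloro-3-methoxyphenyl)-1-(3,4,5-trimethoxyphenyl)propan-1-ol | COc1cccc([C@@H](C)[C@H](c2cc(OC)c(OC)c(OC)c2)O)c1Cl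
F5 | step 7 | 5-[(2R,3R)-7-methoxy-3-methyl-2-(3,4,5-trimethoxyphenyl)-2,3-dihydro-1-benzofuran-5-yl]thianthren-5-ium tetrafluoroborate | c1ccc2c(c1)Sc1ccccc1[S+]2c1cc(OC)c2c(c1)[C@@H](C)[C@H](c1cc(OC)c(OC)c(OC)c1)O2.F[B-](F)(F)F
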